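## Analysis of the target

The target (26) is a guaiane-type sesquiterpenoid monoester in which cyclopentane ring A (C1–C5) and cycloheptene ring B (C1, C5–C10) share the C1–C5 bond, and C1 is one end of the tetrasubstituted ring-fusion alkene C1=C10. C10 and C4 carry methyl groups (C14, C15), C7 carries a 2-hydroxypropan-2-yl group (C11), and the C8 oxygen is acylated by (E)-4-hydroxycinnamic acid (22). The four stereocentres are (4S,5S,7S,8S); H4, H5 and H7 lie on one face (called α here), so the C4 methyl is cis to C6 on ring A, the C7 side chain is β and the C8 oxygen is α. The two ring B substituents are therefore trans and can both sit pseudo-equatorially. The tertiary carbinol dehydrates easily, the tetrasubstituted alkene can migrate under acid, and the cinnamate does not tolerate organometallics, reducing agents, hydrogenation or light. The synthesis is hard because a seven-membered ring must be closed with its only alkene at the ring fusion, and because the C4 methyl has to end up cis to C6 on a flexible bicycle. The route rests on reading ring B as a cyclohept-4-enone: with a carbonyl at C7 the alkene C1=C10 lies across the ring, C5=C1–C10=C9 is the diene of a 1-isopropenylcyclopentene, and C6–C7–C8 is a three-carbon oxyallyl unit that already carries the C8 oxygen.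

## Retrosynthetic reasoning

**C8–O ester bond.** 26 is traced to diol 21 and the phenol-protected acid 24 (through ester 25). The cinnamate is cut first because it would not survive the organometallic, reductive and hydrogenation steps used to build the core. The forward reaction has to acylate the secondary C8 hydroxyl next to the free tertiary C11 hydroxyl; 24 comes from 22 by silylation.

**C6–H and C7–H bonds.** 21 is traced to allylic diol 20, and 20 to its benzyl ether 19. Adding hydrogen across C6=C7 from the face of the C8 hydroxyl fixes C7 relative to C8 with the trans relationship of the target. The forward sequence needs the free hydroxyl as director, so the benzyl group is removed first by a method that leaves both alkenes alone.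

**C7–C11 bond and the two C11–methyl bonds.** 19 is traced through ester 18 and enol triflate 17 to ketone 16. C11 enters by carbonylation and the methyl groups by twofold addition of a methyl organometallic. The cut is made here because the C7 ketone of 16 has one methylene (C6) and one alkoxy methine (C8) as neighbours, so kinetic enolisation should go to C6 only.

**C4–H bond.** 16 is traced through exocyclic alkene 15 and tertiary alcohol 14 to silyl ether 13. A diene that already held the C4 methine would direct the new C5–C6 bond trans to the methyl, which is the wrong relationship. C4 therefore enters as an oxygenated quaternary centre that steers C5 and is then exchanged for hydrogen delivered on the open α face. This exchange is placed before the C11 carbinol exists, because a dehydration could not tell two tertiary alcohols apart.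

**C8–C9 and C5–C6 bonds (ring B).** 13 is traced to diene 7 and the acetal enol silane 11. This cut removes the seven-membered ring in one convergent step, leaves the alkene at C1=C10 and delivers the C8 oxygen together with the C7 ketone. The forward reaction must join the oxygenated cation terminus to C9, close the seven- and not a five-membered ring, and approach C5 anti to the C4 oxygen. C8 needs no kinetic control because it lies next to the ketone and is equilibrated.

**Ring A.** 7 is traced to enyne 6 by ring-closing enyne metathesis, which forms C1=C5 and passes the methylene to C10. 6 comes from terminal alkyne 5, aldehyde 4 and silyl ether 2 of (R)-linalool (1). The quaternary carbinol carbon of 1 becomes C4 and is the only source of absolute configuration.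

**Cation precursor.** 11 is traced to ketone 10 by enol silylation, and 10 to 1,1-dimethoxyacetone (8) and two molecules of benzyl alcohol (9) by acetal exchange. Benzyl is chosen because the ether must later be cleaved without touching the alkenes.

## Alternatives that were turned down

**Alternative 1: arene ring expansion.**
- Disconnection: C5–C1 and C5–C6 are cut, so ring B goes back to a benzene ring (C1, C6–C10) and C5 to a carbene carbon tethered through C4(=O)–C3–C2.
- Key step: Rh2(OAc)4 (divalent rhodium) turns diazoketone A2 into a carbenoid that adds to the C1–C6 bond of the arene. The norcaradiene then opens to the cycloheptatriene A1, so ring A closes and ring B is formed together.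
- For: the aromatic precursor fixes C14, the complete C11 unit and the C8 oxygen before any ring is made. Both rings appear in one catalytic step, and a chiral analogue of Rh2(OAc)4 could set C5. On step count to the bicyclic skeleton, and in having C11 in place from the start, this plan is stronger than the chosen one.
- Against: A1 has three conjugated alkenes where the target keeps one. C6=C7 and the C8=C9 enol ether would have to be saturated, creating C7 and C8, while C1=C10 survives, and nothing distinguishes them. C5 in A1 is α to the C4 ketone and doubly allylic, so the one stereocentre the key step sets is easily lost. The C4 ketone still has to become the methyl-bearing methine.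
- Comparison: the chosen cycloaddition gives ring B at the right oxidation level, with one alkene at C1=C10, an sp3 oxygen at C8 and a ketone where C11 is to be attached.

**Alternative 2: sulfone ring contraction.**
- Disconnection: the C1=C10 alkene is traced to a sulfonyl bridge between C1 and C10 in the eight-membered cyclic sulfone A4.
- Key step: KOH with CCl4 halogenates one α-carbon, the α′-carbanion closes to an episulfone, and loss of the sulfonyl group gives A3, the acetonide of 21.
- For: the alkene position is fixed by the two C–S bonds and no regioisomer is possible. All four stereocentres are in place and untouched, and A3 is two operations from the target. On certainty of alkene placement this plan is at least as strong as the chosen one.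
- Against: the key step makes one bond and no stereocentre. A4 is an eight-membered thiacycle with four stereocentres, closed by C–S bond formation at two secondary carbons, and its stereocentres must be set on a flexible precursor. Both α-carbons are tertiary C–H centres, so halogenation and closure are hindered. The electron-rich alkene formed would also trap the carbene that these conditions generate.
- Comparison: the chosen route makes ring B, two C–C bonds and the C1=C10 alkene in one step from two small pieces, and sets the stereocentres afterwards on the rigid bicycle.

**Alternative 3: [5+2] cycloaddition.**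
- Disconnection: C1–C5 and C9–C10 are cut, giving the alkyne–vinylcyclopropane A6, which derives from 1.
- Key step: [Rh(CO)2Cl]2 (monovalent rhodium) joins the tethered methylalkyne and the siloxy vinylcyclopropane of A6 to give the bicyclic silyl enol ether A5, closing both rings in one event.
- For: both rings form in a single intramolecular catalytic step, where the chosen route needs one step for each ring. The tether dictates the regiochemistry, and the reaction class is dependable. On ring-forming power and regiochemical certainty this plan is stronger.
- Against: A5 has no oxygen at C8. Its enol ether is C6=C7, so electrophilic oxidation would mark C6, the wrong neighbour. After hydrolysis the C7 ketone lies between two methylenes that enolisation cannot tell apart. A6 also needs a siloxycyclopropyl unit attached to the hindered vinyl terminus of 1. C5 is relayed from C4 with the same methyl against silyloxy discrimination as in the chosen route, so nothing is gained there.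
- Comparison: the chosen cycloaddition builds one ring fewer, but its three-carbon partner brings the C8 oxygen on the correct side of the ketone and leaves only one enolisable methylene.

Key step: step 8

Remark on naming: guaiane numbering is used throughout (C14 on C10, C15 on C4, C11 on C7); α is the face of the bicycle that carries H5, β the other face.
Remark on the starting material: (R)-linalool is taken as bought in enantiomerically enriched form, and its enantiomeric purity sets that of the target.

## Steps

Step 1
Reactants: 1 (R)-linalool
Product: 2 (R)-triethyl[(3,7-dimethylocta-1,6-dien-3-yl)oxy]silane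
Conditions: Et3SiOTf, 2,6-lutidine, CH2Cl2, −78 to 0 °C
Reagents that add atoms: triethylsilyl trifluoromethanesulfonate, CC[Si](CC)(CC)OS(=O)(=O)C(F)(F)F
Why: Silylation of a hindered tertiary allylic alcohol needs the silyl triflate with a non-nucleophilic base; the C–O bond is not touched, so the configuration of the future C4 is kept.

Step 2
Reactants: 2 (R)-triethyl[(3,7-dimethylocta-1,6-dien-3-yl)oxy]silane
Product: 4 (R)-4-methyl-4-(triethylsilyloxy)hex-5-enal, via secondary ozonide 3 (not isolated)
Conditions: O3 (1 equiv), CH2Cl2, −78 °C; PPh3, −78 °C to rt
Reagents that add atoms: ozone, [O-][O+]=O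
Why: Ozonolysis with reductive work-up; electrophilic ozone should react much faster with the electron-rich trisubstituted alkene than with the vinyl group next to the quaternary silyloxy carbon, so one equivalent cleaves only the former.

Step 3
Reactants: 4 (R)-4-methyl-4-(triethylsilyloxy)hex-5-enal
Product: 5 (R)-triethyl[(3-methylhept-1-en-6-yn-3-yl)oxy]silane
Conditions: dimethyl (1-diazo-2-oxopropyl)phosphonate, K2CO3, MeOH, 0 °C to rt
Reagents that add atoms: dimethyl (1-diazo-2-oxopropyl)phosphonate, COP(=O)(OC)C(=[N+]=[N-])C(C)=O
Why: Seyferth–Gilbert homologation with the Ohira–Bestmann reagent turns the aldehyde into the terminal alkyne under mild carbonate conditions that the tertiary silyl ether tolerates.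

Step 4
Reactants: 5 (R)-triethyl[(3-methylhept-1-en-6-yn-3-yl)oxy]silane
Product: 6 (R)-triethyl[(3-methyloct-1-en-6-yn-3-yl)oxy]silane
Conditions: n-BuLi, THF, −78 °C; MeI, −78 °C to rt
Reagents that add atoms: iodomethane, CI
Why: Alkylation of the lithium acetylide; the acetylenic C–H is the only acidic site.

Step 5
Reactants: 6 (R)-triethyl[(3-methyloct-1-en-6-yn-3-yl)oxy]silane
Product: 7 (R)-triethyl{[1-methyl-3-(prop-1-en-2-yl)cyclopent-2-en-1-yl]oxy}silane
Conditions: second-generation Grubbs catalyst RuCl2(=CHPh)(H2IMes)(PCy3) (5 mol %), CH2Cl2, 40 °C
Reagents that add atoms: none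
Why: Ring-closing enyne metathesis of a 1,6-enyne in the exo mode closes ring A through C1=C5 and transfers the methylene to C10, so the methyl-capped alkyne becomes the isopropenyl group; no stereocentre is made or touched.

Step 6
Reactants: 8 1,1-dimethoxyacetone; 9 benzyl alcohol
Product: 10 1,1-bis(benzyloxy)propan-2-one
Conditions: TsOH (cat.), 9 (3 equiv in all, neat), 60 °C, reduced pressure (removal of MeOH)
Reagents that add atoms: benzyl alcohol (second equivalent of 9), OCc1ccccc1
Why: Acid-catalysed acetal exchange replaces both methoxy groups of 8, so two molecules of 9 are incorporated and two of methanol are released. Removal of the volatile methanol drives the equilibrium to the dibenzyl acetal, and the ketone stays free because acyclic ketals of it are not favoured under these conditions.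

Step 7
Reactants: 10 1,1-bis(benzyloxy)propan-2-one
Product: 11 3,3-bis(benzyloxy)-2-(trimethylsiloxy)prop-1-ene
Conditions: LiN(i-Pr)2 (LDA), THF, −78 °C; Me3SiCl
Reagents that add atoms: chlorotrimethylsilane, C[Si](C)(C)Cl
Why: Kinetic deprotonation takes the methyl protons and not the hindered acetal methine, and O-silylation of the enolate gives the enol silane.

Step 8
Reactants: 7 (R)-triethyl{[1-methyl-3-(prop-1-en-2-yl)cyclopent-2-en-1-yl]oxy}silane; 11 3,3-bis(benzyloxy)-2-(trimethylsiloxy)prop-1-ene
Product: 13 8α-benzyloxy-4α-(triethylsilyloxy)-5αH-11,12,13-trinorguai-1(10)-en-7-one, via 8β-benzyloxy epimer 12 (not isolated)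
Conditions: Me3SiOTf (0.2 equiv), 2,6-di-tert-butyl-4-methylpyridine (0.3 equiv), CH2Cl2, −78 °C; Et3N; then DBU, MeOH, rt
Reagents that add atoms: none
Why: The silyl triflate removes one benzyloxy group of 11 and leaves a 1-benzyloxy-2-siloxyallyl cation that is polarised: the former acetal carbon (C8) is the electrophilic end and the enol silane carbon (C6) the nucleophilic end. The unhindered and most nucleophilic diene terminus C9 of 7 adds to C8, an allyl cation spread over C10–C1–C5 results, and C6 captures it at C5; loss of the silyl group from the carbonyl oxygen regenerates the silyl triflate. The closest known reaction type is the [4+3] cycloaddition of alkoxy-substituted siloxyallyl cations, made from enol silanes of 1,1-dialkoxyacetones, with 1,3-dienes. Ring B closes in the second bond formation as a seven-membered ring, 7-endo with respect to the allyl cation so that C1=C10 ends up inside the ring; the 5-exo alternative (C6 to C10) would have to build a quaternary carbon and is open mainly to cation formed from the s-trans diene. C5 is set by C4: C6 is expected to approach the cyclopentenyl end of the cation on the face away from the triethylsilyloxy group, which leaves H5 on the α face. C8 is formed without reliable control (12 alongside 13) and is then set thermodynamically by DBU in the same flask, because the 8α-benzyloxy group of 13 can sit pseudo-equatorially on ring B. The step needs C8-to-C9 regiochemistry (secured by the polarity of the cation and the substitution of the diene), seven- over five-ring closure, and attack anti to the C4 oxygen; the hindered pyridine keeps triflic acid from ionising the tertiary allylic C4–O bond of 7.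

Step 9
Reactants: 13 8α-benzyloxy-4α-(triethylsilyloxy)-5αH-11,12,13-trinorguai-1(10)-en-7-one
Product: 14 8α-benzyloxy-4α-hydroxy-5αH-11,12,13-trinorguai-1(10)-en-7-one
Conditions: HF·pyridine, THF/pyridine, 0 °C to rt
Reagents that add atoms: none
Why: Fluoride-driven cleavage of the tertiary triethylsilyl ether; C4 is no longer allylic, so the mildly acidic medium should not ionise it, and the ketone, benzyl ether and alkene are inert.

Step 10
Reactants: 14 8α-benzyloxy-4α-hydroxy-5αH-11,12,13-trinorguai-1(10)-en-7-one
Product: 15 8α-benzyloxy-5αH-11,12,13-trinorguaia-1(10),4(15)-dien-7-one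
Conditions: SOCl2, pyridine, CH2Cl2, −40 to 0 °C
Reagents that add atoms: none
Why: Dehydration through the chlorosulfite with pyridine as base is an anti E2 elimination; H5 is syn to the leaving group and cannot be removed this way, whereas the methyl protons are always antiperiplanar. Proton loss from C3 in place of C15 would be harmless, since the next step gives the same saturated product.

Step 11
Reactants: 15 8α-benzyloxy-5αH-11,12,13-trinorguaia-1(10),4(15)-dien-7-one
Product: 16 8α-benzyloxy-4αH,5αH-11,12,13-trinorguai-1(10)-en-7-one
Conditions: H2 (1 atm), platinum on carbon (Pt/C), EtOAc, rt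
Reagents that add atoms: none
Why: Heterogeneous hydrogenation should occur on the open α face of ring A, anti to C6, placing H4 α and the methyl β (cis to C6) as in the target. The tetrasubstituted C1=C10 alkene and the benzyl ether are expected to be inert to platinum under these mild conditions.

Step 12
Reactants: 16 8α-benzyloxy-4αH,5αH-11,12,13-trinorguai-1(10)-en-7-one
Product: 17 8α-benzyloxy-4αH,5αH-11,12,13-trinorguaia-1(10),6-dien-7-yl trifluoromethanesulfonate
Conditions: KN(SiMe3)2 (KHMDS), THF, −78 °C; PhNTf2
Reagents that add atoms: N-phenylbis(trifluoromethanesulfonimide), O=S(=O)(N(c1ccccc1)S(=O)(=O)C(F)(F)F)C(F)(F)F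
Why: Kinetic deprotonation by a bulky amide takes the C6 methylene in preference to the alkoxy-substituted methine C8, and O-triflation traps the enolate; C8 is not touched.

Step 13
Reactants: 17 8α-benzyloxy-4αH,5αH-11,12,13-trinorguaia-1(10),6-dien-7-yl trifluoromethanesulfonate
Product: 18 methyl 8α-benzyloxy-4αH,5αH-12,13-dinorguaia-1(10),6-dien-11-oate
Conditions: Pd(OAc)2, 1,3-bis(diphenylphosphino)propane, CO (1 atm), Et3N, MeOH/DMF, 60 °C
Reagents that add atoms: carbon monoxide, [C-]#[O+]; methanol, CO
Why: Palladium-catalysed methoxycarbonylation: oxidative addition of the enol triflate to zerovalent palladium, CO insertion and methanolysis install C11 as the ester carbon with C6=C7 in place.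

Step 14
Reactants: 18 methyl 8α-benzyloxy-4αH,5αH-12,13-dinorguaia-1(10),6-dien-11-oate
Product: 19 8α-benzyloxy-4αH,5αH-guaia-1(10),6-dien-11-ol
Conditions: MeLi (3.5 equiv), Et2O/THF, −78 to 0 °C
Reagents that add atoms: methyllithium, [Li]C
Why: Twofold 1,2-addition of the hard organolithium to the ester (two methyl groups enter, methoxide leaves) gives the tertiary carbinol; conjugate addition to the hindered β-carbon C6 is not expected.

Step 15
Reactants: 19 8α-benzyloxy-4αH,5αH-guaia-1(10),6-dien-11-ol
Product: 20 4αH,5αH-guaia-1(10),6-diene-8α,11-diol
Conditions: lithium 4,4′-di-tert-butylbiphenylide (LiDBB), THF, −78 °C; MeOH, aq. NH4Cl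
Reagents that add atoms: none
Why: Single-electron reductive cleavage of the benzyl ether by the arene radical anion; the electron enters the benzyl ring and the benzylic C–O bond breaks, while isolated alkenes and the tertiary alkoxide are not reduced at this temperature.

Step 16
Reactants: 20 4αH,5αH-guaia-1(10),6-diene-8α,11-diol
Product: 21 4αH,5αH,7αH-guai-1(10)-ene-8α,11-diol
Conditions: H2 (1 atm), [Ir(cod)(PCy3)(py)]PF6 (5 mol %), CH2Cl2, 0 °C to rt
Reagents that add atoms: none
Why: Hydroxyl-directed hydrogenation: iridium held by the α-oriented C8 hydroxyl (with the C11 hydroxyl as a second ligand) should deliver hydrogen to the α face of C6=C7, placing H7 α and the side chain β, trans to the C8 oxygen. The tetrasubstituted C1=C10 alkene is only homoallylic to the hydroxyl and more hindered, so it should react much more slowly, and the reaction is stopped after one equivalent of hydrogen.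

Step 17
Reactants: 22 (E)-4-hydroxycinnamic acid
Product: 24 (E)-4-(tert-butyldimethylsilyloxy)cinnamic acid, via bis-silyl derivative 23 (not isolated)
Conditions: t-BuMe2SiCl (2.2 equiv), imidazole, DMF, rt; then AcOH, THF/H2O, rt
Reagents that add atoms: tert-butyldimethylsilyl chloride, CC(C)(C)[Si](C)(C)Cl
Why: Both acidic oxygens are silylated, and the far more labile silyl ester is then hydrolysed selectively, leaving the phenol protected.

Step 18
Reactants: 21 4αH,5αH,7αH-guai-1(10)-ene-8α,11-diol; 24 (E)-4-(tert-butyldimethylsilyloxy)cinnamic acid
Product: 25 8-O-[(E)-4-(tert-butyldimethylsilyloxy)cinnamoyl]-4αH,5αH,7αH-guai-1(10)-ene-8α,11-diol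
Conditions: DCC, DMAP, CH2Cl2, 0 °C to rt
Reagents that add atoms: none
Why: Steglich esterification; the secondary C8 hydroxyl is acylated, while the tertiary C11 hydroxyl should not react under these conditions.

Step 19
Reactants: 25 8-O-[(E)-4-(tert-butyldimethylsilyloxy)cinnamoyl]-4αH,5αH,7αH-guai-1(10)-ene-8α,11-diol
Product: 26 8-O-[(E)-4-hydroxycinnamoyl]-4αH,5αH,7αH-guai-1(10)-ene-8α,11-diol, the target
Conditions: Bu4NF, AcOH, THF, 0 °C
Reagents that add atoms: none
Why: Fluoride cleaves the phenolic silyl ether; the acetic acid buffer keeps the phenoxide from attacking the ester or promoting acyl shift.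

## Compound list

1 | (R)-linalool | C=C[C@](C)(O)CCC=C(C)C | starting material
2 | (R)-triethyl[(3,7-dimethylocta-1,6-dien-3-yl)oxy]silane | C=C[C@](C)(O[Si](CC)(CC)CC)CCC=C(C)C | intermediate
3 | 3,3-dimethyl-5-[(R)-3-methyl-3-(triethylsilyloxy)pent-4-enyl]-1,2,4-trioxolane (secondary ozonide, not isolated) | CC1(C)OOC(CC[C@](C)(C=C)O[Si](CC)(CC)CC)O1 | intermediate
4 | (R)-4-methyl-4-(triethylsilyloxy)hex-5-enal | O=CCC[C@](C)(C=C)O[Si](CC)(CC)CC | intermediate
5 | (R)-triethyl[(3-methylhept-1-en-6-yn-3-yl)oxy]silane | C#CCC[C@](C)(C=C)O[Si](CC)(CC)CC | intermediate
6 | (R)-triethyl[(3-methyloct-1-en-6-yn-3-yl)oxy]silane | CC#CCC[C@](C)(C=C)O[Si](CC)(CC)CC | intermediate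
7 | (R)-triethyl{[1-methyl-3-(prop-1-en-2-yl)cyclopent-2-en-1-yl]oxy}silane | C=C(C)C1=C[C@](C)(O[Si](CC)(CC)CC)CC1 | intermediate
8 | 1,1-dimethoxyacetone | COC(OC)C(C)=O | starting material
9 | benzyl alcohol | OCc1ccccc1 | starting material
10 | 1,1-bis(benzyloxy)propan-2-one | CC(=O)C(OCc1ccccc1)OCc1ccccc1 | intermediate
11 | 3,3-bis(benzyloxy)-2-(trimethylsiloxy)prop-1-ene | C=C(O[Si](C)(C)C)C(OCc1ccccc1)OCc1ccccc1 | intermediate
12 | 8β-benzyloxy-4α-(triethylsilyloxy)-5αH-11,12,13-trinorguai-1(10)-en-7-one (not isolated) | CC1=C2CC[C@@](C)(O[Si](CC)(CC)CC)[C@@H]2CC(=O)[C@H](OCc3ccccc3)C1 | intermediate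
13 | 8α-benzyloxy-4α-(triethylsilyloxy)-5αH-11,12,13-trinorguai-1(10)-en-7-one | CC1=C2CC[C@@](C)(O[Si](CC)(CC)CC)[C@@H]2CC(=O)[C@@H](OCc3ccccc3)C1 | intermediate
14 | 8α-benzyloxy-4α-hydroxy-5αH-11,12,13-trinorguai-1(10)-en-7-one | CC1=C2CC[C@@](C)(O)[C@@H]2CC(=O)[C@@H](OCc3ccccc3)C1 | intermediate
15 | 8α-benzyloxy-5αH-11,12,13-trinorguaia-1(10),4(15)-dien-7-one | CC1=C2CCC(=C)[C@@H]2CC(=O)[C@@H](OCc3ccccc3)C1 | intermediate
16 | 8α-benzyloxy-4αH,5αH-11,12,13-trinorguai-1(10)-en-7-one | CC1=C2CC[C@H](C)[C@@H]2CC(=O)[C@@H](OCc3ccccc3)C1 | intermediate
17 | 8α-benzyloxy-4αH,5αH-11,12,13-trinorguaia-1(10),6-dien-7-yl trifluoromethanesulfonate | CC1=C2CC[C@H](C)[C@@H]2C=C(OS(=O)(=O)C(F)(F)F)[C@@H](OCc3ccccc3)C1 | intermediate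
18 | methyl 8α-benzyloxy-4αH,5αH-12,13-dinorguaia-1(10),6-dien-11-oate | CC1=C2CC[C@H](C)[C@@H]2C=C(C(=O)OC)[C@@H](OCc3ccccc3)C1 | intermediate
19 | 8α-benzyloxy-4αH,5αH-guaia-1(10),6-dien-11-ol | CC1=C2CC[C@H](C)[C@@H]2C=C(C(C)(C)O)[C@@H](OCc3ccccc3)C1 | intermediate
20 | 4αH,5αH-guaia-1(10),6-diene-8α,11-diol | CC1=C2CC[C@H](C)[C@@H]2C=C(C(C)(C)O)[C@@H](O)C1 | intermediate
21 | 4αH,5αH,7αH-guai-1(10)-ene-8α,11-diol | CC1=C2CC[C@H](C)[C@@H]2C[C@H](C(C)(C)O)[C@@H](O)C1 | intermediate
22 | (E)-4-hydroxycinnamic acid | OC(=O)/C=C/c1ccc(O)cc1 | starting material
23 | tert-butyldimethylsilyl (E)-4-(tert-butyldimethylsilyloxy)cinnamate (not isolated) | CC(C)(C)[Si](C)(C)OC(=O)/C=C/c1ccc(O[Si](C)(C)C(C)(C)C)cc1 | intermediate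
24 | (E)-4-(tert-butyldimethylsilyloxy)cinnamic acid | OC(=O)/C=C/c1ccc(O[Si](C)(C)C(C)(C)C)cc1 | intermediate
25 | 8-O-[(E)-4-(tert-butyldimethylsilyloxy)cinnamoyl]-4αH,5αH,7αH-guai-1(10)-ene-8α,11-diol | CC1=C2CC[C@H](C)[C@@H]2C[C@H](C(C)(C)O)[C@@H](OC(=O)/C=C/c2ccc(O[Si](C)(C)C(C)(C)C)cc2)C1 | intermediate
26 | (4S,5S,7S,8S)-8-O-[(E)-4-hydroxycinnamoyl]guai-1(10)-ene-8,11-diol (CNP0403230.1) | CC1=C2CC[C@H](C)[C@@H]2C[C@H](C(C)(C)O)[C@@H](OC(=O)/C=C/c2ccc(O)cc2)C1 | target

## Step count and least certain steps

Total: 19 steps. Longest linear sequence: 16 steps (steps 1–5, 8–16, 18 and 19). Steps 6 and 7 (cation precursor) and step 17 (acid) are side branches.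

**Step 8 (key step).**
- The allyl cation formed after the first bond may be intercepted before the seven-membered ring closes, by proton loss or by five-ring closure at C10 when the diene reacts from its s-trans form.
- The silyl triflate may ionise the tertiary allylic C4–O bond of the diene and destroy it.
- Facial discrimination between methyl and triethylsilyloxy at C4 may be modest. The C5 diastereomers can be separated while C4 is still a stereocentre, but material is lost.
- The base equilibration at C8 may be less one-sided than the conformational analysis suggests, because α-alkoxy ketones have a dipolar preference for the axial position; the epimers would then be separated and the minor one resubmitted to the base.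
- Fallback, from 7 back to 13: the same benzyloxy-substituted oxyallyl unit is generated without any Lewis acid from the chloro ketone 1-(benzyloxy)-3-chloropropan-2-one F1, by dehydrochlorination with Et3N in 2,2,2-trifluoroethanol in the presence of 7. This is the [4+3] chemistry of α-alkoxy-α′-chloro ketones. The unsilylated cation is less electrophilic and spares the C4–O bond. The crude α-benzyloxy ketone is equilibrated with DBU in MeOH as in step 8 and rejoins the route at 13.

**Step 10.**
- Regiocontrol of the elimination may be lost: if the chlorosulfite ionises or eliminates in a syn fashion, the allylic proton at C5 is removed, the new alkene moves into conjugation with C1=C10 and the C5 stereocentre is erased.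
- Fallback, from 14 to 16, bypassing steps 10 and 11: 14 is acylated with methyl chlorooxoacetate (pyridine, DMAP, CH2Cl2) to the tertiary methyl oxalate F2. F2 is then reduced with Bu3SnH and AIBN in toluene at 110 °C, a Barton–McCombie-type radical deoxygenation. The planar C4 radical should take its hydrogen on the open α face, anti to C6, which gives 16 directly without any alkene intermediate.

**Step 15.**
- Electron transfer may break the allylic C8–O bond in place of the benzylic one, giving deoxygenation at C8, or the conditions may cause partial alkene migration.
- Fallback, from 18 to 20: the benzyl ether is removed one step earlier and without reduction. 18 is treated with BCl3 and pentamethylbenzene in CH2Cl2 at −78 °C to give methyl 8α-hydroxy-4αH,5αH-12,13-dinorguaia-1(10),6-dien-11-oate F3; the ester deactivates the allylic position against ionisation. Excess MeLi then converts F3 into 20.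

**Step 16.**
- The freely rotating C11 hydroxyl may direct the catalyst to the β face of C6=C7.
- The hindered trisubstituted alkene may react slowly enough that the tetrasubstituted C1=C10 alkene, homoallylic to the C8 hydroxyl, is also reduced.
- The acidic iridium hydride species may ionise the tertiary allylic C11–O bond before reduction is complete.
- Fallback, from 18 to 21: the hydrogenation is done at the ester stage, where the C8 hydroxyl is the only director. 18 is debenzylated with BCl3 and pentamethylbenzene to the hydroxy ester F3. F3 is hydrogenated with [Rh(nbd)(dppb)]BF4 under H2 pressure in CH2Cl2; this cationic rhodium catalyst, held by the hydroxyl and the ester carbonyl, is known for directed reduction of α-alkylidene β-hydroxy esters and leaves tetrasubstituted alkenes alone. The product is methyl 8α-hydroxy-4αH,5αH,7αH-12,13-dinorguai-1(10)-en-11-oate F4. MeLi with CeCl3 in THF at −78 °C then gives 21.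

## Further compounds

F1 | step 8 | 1-(benzyloxy)-3-chloropropan-2-one | O=C(CCl)COCc1ccccc1
F2 | step 10 | methyl oxalate of 14 (8α-benzyloxy-7-oxo-5αH-11,12,13-trinorguai-1(10)-en-4α-yl methyl oxalate) | CC1=C2CC[C@@](C)(OC(=O)C(=O)OC)[C@@H]2CC(=O)[C@@H](OCc3ccccc3)C1
F3 | step 15 | methyl 8α-hydroxy-4αH,5αH-12,13-dinorguaia-1(10),6-dien-11-oate | CC1=C2CC[C@H](C)[C@@H]2C=C(C(=O)OC)[C@@H](O)C1
F4 | step 16 | methyl 8α-hydroxy-4αH,5αH,7αH-12,13-dinorguai-1(10)-en-11-oate | CC1=C2CC[C@H](C)[C@@H]2C[C@H](C(=O)OC)[C@@H](O)C1
A1 | alternative 1 | 15-norguaia-1(10),6,8-trien-4-one with the C8 enol oxygen and the C11 oxygen joined as an acetonide | CC1=C2CCC(=O)[C@@H]2C=C3C(=C1)OC(C)(C)OC3(C)C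
A2 | alternative 1 | 1-diazo-4-(2,2,4,4,7-pentamethyl-4H-1,3-benzodioxin-6-yl)butan-2-one | [N-]=[N+]=CC(=O)CCc1cc2c(cc1C)OC(C)(C)OC2(C)C
A3 | alternative 2 | 8,11-O-isopropylidene derivative of guai-1(10)-ene-8α,11-diol | CC1=C2CC[C@H](C)[C@@H]2C[C@H]2[C@@H](OC(C)(C)OC2(C)C)C1
A4 | alternative 2 | eight-membered cyclic sulfone with the sulfonyl group between C1 and C10, carrying the same acetonide | CC1S(=O)(=O)C2CC[C@H](C)[C@@H]2C[C@H]2[C@@H](OC(C)(C)OC2(C)C)C1
A5 | alternative 3 | 7-(tert-butyldimethylsilyloxy)-4α-(triethylsilyloxy)-11,12,13-trinorguaia-1(10),6-diene | CC1=C2CC[C@@](C)(O[Si](CC)(CC)CC)[C@@H]2C=C(O[Si](C)(C)C(C)(C)C)CC1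
A6 | alternative 3 | (E)-1-(tert-butyldimethylsilyloxy)-1-[3-methyl-3-(triethylsilyloxy)oct-1-en-6-yn-1-yl]cyclopropane | CC#CCC[C@@](C)(O[Si](CC)(CC)CC)/C=C/C1(O[Si](C)(C)C(C)(C)C)CC1
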